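Remark on the chemistry: lignan numbering is used throughout (C7 and C7' benzylic, C8 and C8' ring-fusion carbons, C9 and C9' the OCH2 carbons; Ar1 = 4-hydroxy-3-methoxyphenyl on C7, Ar2 = 3-methoxy-4-prenyloxyphenyl on C7'; ring 1 = C7–O–C9'–C8'–C8, ring 2 = C7'–O–C9–C8–C8'). Both enantiomers of α,α-diphenylprolinol trimethylsilyl ether are taken to be commercial.

## Analysis of the target

The target is a 2,6-diaryl-3,7-dioxabicyclo[3.3.0]octane (furofuran) in which two tetrahydrofuran rings share the C8–C8' bond in a cis fusion. It has four contiguous stereocentres, C7 (R), C8 (S), C8' (S) and C7' (R), and both aryl groups sit on the convex (exo) face, cis to the neighbouring ring-fusion hydrogen. The core is C2-symmetric, but the substituents are not: Ar1 carries a free phenol and Ar2 a prenyl ether, so the two aryl groups must be told apart at some point. Both C7–O and C7'–O are electron-rich benzylic ether bonds that ionise under acid (epimerisation towards the endo isomers, which are barely less stable) and are open to hydrogenolysis. The prenyl ether is labile to Lewis and Brønsted acids and its alkene is a nucleophile and a hydroboration site, and the phenol must be masked during organometallic steps. The difficulty is therefore absolute control of a skeleton with no functionality beyond ethers, kinetic exo placement of two aryl groups, and a late, mild entry of the prenyl group. The strategy rests on one feature: C7' bears a donor aryl group and C8 can carry a lactone carbonyl (C7), so a cyclopropane C7'–C8 bond spanning C8' is a latent benzylic cation next to a C9 hydroxyl, and opening it closes ring 2 onto a lactone that later becomes ring 1.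

## Retrosynthetic reasoning

**Phenol and prenyl ether (22 ⇒ 21 ⇒ 19).** The last bond cut is the O–Si bond of silyl ether 21, because fluoride leaves the prenyl ether and both benzylic ethers alone. The prenyl group of 21 is then cut at its C=C bond, which traces it to the allyl ether 19 and alkene 20 by cross-metathesis. This is preferred to carrying the prenyl ether through the route, since it would not survive the Lewis acid of the key step or the acid of the last ring closure. It is also preferred to a silyl ether on Ar2, which would be cleaved by hydroxide at the cyclopropane stage, after which the free p-hydroxyphenyl group would open the ring to a quinone methide. The allyl ether is a strong donor, tolerates every step, and becomes the prenyl ether without a deprotection and re-alkylation.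

**Ring 1 and Ar1 (19 ⇒ 18 ⇒ 13 + 17; 13 ⇒ 12; 17 ⇒ 16 ⇒ 14 + 15).** Ring 1 is opened at the C7–O bond, giving diol 18, and the C7–Ar1 bond is then cut, giving lactol 13 and aryl Grignard reagent 17. Cutting here lets Ar1 arrive on its own, already carrying the protected phenol, which solves the desymmetrisation without any statistical step. The forward closure passes through a benzylic cation at C7, so the configuration of the carbinol in 18 need not be controlled; the C9' hydroxyl must attack the face that puts Ar1 exo. Lactol 13 is the reduction product of lactone 12, and 17 comes from bromide 16, the silyl ether of phenol 14 made with silyl chloride 15.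

**Ring 2 (12 ⇒ 11), the key disconnection.** The C7'–O bond of lactone 12 is cut and C7' is reconnected to C8, which gives the cyclopropane lactone 11. This is the one place in the skeleton where a donor (Ar2 on C7') and an acceptor (the C7 carbonyl on C8) flank a single bond, so a Lewis acid can ionise exactly that bond. The gain is large: ring 2, the C7'–O bond and the stereocentres C7' and C8 all come from a strain-driven isomerisation that needs no reagent. The forward step has to ionise only C7'–C8, deliver the C9 oxygen to C7' with Ar2 exo, and reprotonate C8 to the cis-fused bicycle; C8' is the only centre that passes through unchanged, so it alone must be set in absolute terms.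

**The two carbonyl groups on C8 (11 ⇒ 9 ⇒ 7 ⇒ 5).** The C9 hydroxymethyl group of 11 is traced to the carboxylic acid 9, the acid to ester 7, and the lactone of 7 to the formyl diester 5. The two ester groups of 5 differ only in their relation to the C9' carbon: after reduction of the aldehyde, only the ester on the same face can lactonise, and the other, cis to the aryl group, is left to become C9. The reduction of the acid has to spare both the lactone and the allyl group, which rules out hydroborating reductants and calls for an activated acyl derivative (10) and a borohydride.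

**The cyclopropane (5 ⇒ 3 + 4; 3 ⇒ 1 + 2).** The C7'–C8 and C8'–C8 bonds of 5 are cut, which leads to enal 3 and bromomalonate 4. An amine-catalysed conjugate addition followed by ring closure builds the three-membered ring and sets C8' (and, temporarily, C7') under catalyst control with the aryl and formyl groups trans. The trans arrangement matters because it puts the later lactone on the face away from Ar2. Enal 3 is the allyl ether of 1, made with bromide 2.

## Alternatives that were turned down

**Alternative 1: conjugate addition–aldol on a chiral butenolide.** The disconnection cuts C7–C8 and C7'–C8'. In the forward key step the lithiated dithiane A3 adds to the acetal butenolide A2 at C8, and the lactone enolate is trapped at C8' by aldehyde A4 to give the trans,trans lactone A1.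
- For it: the step is convergent, installs both aryl groups and both ring-fusion centres in one flask, and uses an auxiliary known for high facial control. On convergence it is stronger than the chosen route.
- Against it: neither ring of the target is formed. A1 still needs reduction of the lactone and the acetal, dithiane removal, ketone reduction, two cationic ring closures and desilylation. Dithiane cleavage uses thiophilic or oxidising reagents that attack the prenyl alkene, and both C7 and C7' would be set by acid closures in the presence of the acid-labile prenyl ether. The auxiliary in A2 is the (1S,2R,5S)-menthyl group, from the less abundant enantiomeric series, and is used stoichiometrically.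
- Comparison: the chosen route gives up some convergence. In return it has catalytic absolute control, sets C7' in the step that also closes ring 2, and has a single cationic closure carried out before the prenyl group exists.

**Alternative 2: titanocene radical cascade.** The disconnection cuts C8–C8' and C7'–O. In the forward key step Cp2TiCl (trivalent titanium) opens the epoxide of ether A6 to a C8 radical, which cyclises onto the cinnamyl alkene to form ring 1; oxidation with iodine then lets the C9 alkoxide capture C7' to form ring 2, giving the bis-silyl furofuran A5.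
- For it: it is clearly shorter, since the whole bicycle appears in one operation. On step economy it is stronger than the chosen route.
- Against it: three stereocentres (C8, C8', C7') must follow from the single carbinol centre of A6 through a radical cyclisation and a cation capture, neither of which has a strong stereochemical bias, so diastereomers and reduced monocyclic products are to be expected. A6 needs an enantiopure, very acid-labile p-oxygenated benzylic epoxy carbinol, typically reached by a resolution that discards half of the material. Titanium is stoichiometric, and iodine meets two electron-rich arenes. A5 still needs a selective cleavage of one aryl silyl ether beside another before the prenyl group can go on.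
- Comparison: the chosen route is longer, but each stereocentre is set in a separate event that can be argued on its own, and the aryl groups are differentiated from the start.

**Alternative 3: bidirectional hydroboration.** The disconnection cuts both C9–O and C9'–O bonds to the hydroxyl groups of a C2-symmetric tetraol. In the forward key step a hindered dialkylborane adds to both terminal methylenes of diene diol A8 anti to the allylic oxygen, and oxidation gives tetraol A7 with the (8S,8'S) pair.
- For it: it uses the symmetry of the core fully and reaches the symmetrical skeleton quickly. For a symmetrical furofuran it would be stronger than the chosen route.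
- Against it: the target is not symmetrical. A7 carries two identical aryl groups, so after double cyclisation and desilylation the bis-phenol A9 would have to be prenylated once on one of two equivalent phenols, a statistical step that cannot exceed about half conversion to the wanted product. Two acyclic 1,2-inductions must both succeed, and both benzylic carbinol centres are then erased in two acid closures.
- Comparison: the chosen route uses no symmetry. In return the two aryl groups are distinct from the first step and each is introduced only once.

Key step: step 6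

## Route

Step 1
Reactants: 1 coniferaldehyde; 2 allyl bromide
Product: 3 (E)-3-[4-(allyloxy)-3-methoxyphenyl]prop-2-enal
Conditions: allyl bromide, K2CO3, acetone, reflux
Reagents that add atoms: allyl bromide (2), C=CCBr
Why: Williamson O-alkylation of the phenoxide (SN2 on the allylic bromide); carbonate does not touch the enal and no stereocentre is formed.

Step 2
Reactants: 3 (E)-3-[4-(allyloxy)-3-methoxyphenyl]prop-2-enal; 4 diethyl bromomalonate
Product: 5 diethyl (2S,3R)-3-[4-(allyloxy)-3-methoxyphenyl]-2-formylcyclopropane-1,1-dicarboxylate
Conditions: (R)-α,α-diphenylprolinol trimethylsilyl ether (20 mol %), 2,6-lutidine (1.1 equiv), CH2Cl2, 0 °C to rt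
Reagents that add atoms: diethyl bromomalonate (4), CCOC(=O)C(Br)C(=O)OCC
Why: Iminium–enamine Michael-initiated ring closure: the bromomalonate anion adds to the β-carbon on the face left open by the diphenyl(silyloxy)methyl group of the (R)-catalyst (C7' becomes R), and the enamine then displaces bromide in a 3-exo-tet alkylation that places the formyl group trans to the aryl group (C8' becomes S); the hindered base 2,6-lutidine avoids base-induced opening of the product.

Step 3
Reactants: 5 diethyl (2S,3R)-3-[4-(allyloxy)-3-methoxyphenyl]-2-formylcyclopropane-1,1-dicarboxylate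
Product: 7 ethyl (1R,5S,6R)-6-[4-(allyloxy)-3-methoxyphenyl]-2-oxo-3-oxabicyclo[3.1.0]hexane-1-carboxylate, via hydroxymethyl diester 6 (not isolated)
Conditions: NaBH4 (0.5 equiv), EtOH, −20 °C; AcOH; then PPTS (cat.), CH2Cl2, rt
Reagents that add atoms: none
Why: Chemoselective borohydride reduction of the aldehyde, after which the primary alcohol of 6 acylates itself with the only ester on its own face (lactonisation), leaving the ester cis to the aryl group; substoichiometric hydride at low temperature limits attack on the activated lactone, and the existing stereocentres are untouched.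

Step 4
Reactants: 7 ethyl (1R,5S,6R)-6-[4-(allyloxy)-3-methoxyphenyl]-2-oxo-3-oxabicyclo[3.1.0]hexane-1-carboxylate
Product: 9 (1R,5S,6R)-6-[4-(allyloxy)-3-methoxyphenyl]-2-oxo-3-oxabicyclo[3.1.0]hexane-1-carboxylic acid, via dilithium hydroxy dicarboxylate 8 (not isolated)
Conditions: LiOH·H2O (4 equiv), THF/H2O (3:1), 0 °C to rt; then 1 M HCl to pH 2–3 at 0 °C, EtOAc
Reagents that add atoms: lithium hydroxide, [Li+].[OH-]
Why: Saponification opens the lactone and cleaves the ethyl ester to dicarboxylate 8; on cold acidification only the carboxyl cis to the hydroxymethyl group can relactonise, so the free acid ends up on the aryl face whichever ester was cleaved first; the allyl ether is inert to hydroxide.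

Step 5
Reactants: 9 (1R,5S,6R)-6-[4-(allyloxy)-3-methoxyphenyl]-2-oxo-3-oxabicyclo[3.1.0]hexane-1-carboxylic acid
Product: 11 (1R,5S,6R)-6-[4-(allyloxy)-3-methoxyphenyl]-1-(hydroxymethyl)-3-oxabicyclo[3.1.0]hexan-2-one, via isobutyl carbonic mixed anhydride 10 (not isolated)
Conditions: i-BuOCOCl, N-methylmorpholine, THF, −15 °C; then NaBH4, H2O, −15 to 0 °C
Reagents that add atoms: none
Why: Reduction of a carboxylic acid through its mixed carbonic anhydride 10; borohydride attacks the activated acyl carbon much faster than the lactone and leaves the allyl group alone, which a borane would hydroborate; the configuration at C8 is kept.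

Step 6
Reactants: 11 (1R,5S,6R)-6-[4-(allyloxy)-3-methoxyphenyl]-1-(hydroxymethyl)-3-oxabicyclo[3.1.0]hexan-2-one
Product: 12 (1S,5S,6R)-6-[4-(allyloxy)-3-methoxyphenyl]-3,7-dioxabicyclo[3.3.0]octan-2-one
Conditions: Sc(OTf)3 (10 mol %), CH2Cl2 (0.02 M), 0 °C to rt
Reagents that add atoms: none
Why: Sc(OTf)3 binds the lactone carbonyl, probably chelated by the C9 hydroxyl, and heterolyses the C7'–C8 bond, the only cyclopropane bond that joins the donor-bearing carbon to the acceptor-bearing carbon, to give a benzylic cation at C7' stabilised by the p-allyloxy group and a scandium lactone enolate at C8. The closest known reaction type is the Lewis-acid-catalysed ring-opening cyclisation of donor–acceptor cyclopropanes by a tethered hydroxyl group, which enlarges the three-membered ring to a tetrahydrofuran; because the nucleophile here sits on the acceptor carbon, a backside displacement is impossible and the reaction must pass through the ion pair. After rotation about C8'–C7' the C9 hydroxyl adds to the trigonal C7' in a 5-exo-trig closure (the C7'–aryl π bond of the quinone-methide-like cation lies outside the new ring), which forms the C7'–O bond and ring 2. C7' is controlled by allylic 1,3-strain in the cation: H8' lies in the cation plane beside the aryl group, so attack from the side of C8 places the aryl group trans to C9', that is exo (R). C8 is set by protonation of the enolate from the convex face, opposite the new ring, the only path to a cis-fused bicyclo[3.3.0] system; this centre is epimerisable and the cis fusion is the stable one (S). C8' is not touched and relays the absolute configuration of step 2 to both new centres. The step needs ionisation of C7'–C8 in preference to loss of the C9 hydroxyl, and capture by that hydroxyl in preference to elimination or arene alkylation; the lactone carbonyl as the better Lewis-basic site, the inability of the carbonyl oxygen to reach C7' without a bridgehead double bond, and the proximity of the hydroxyl at high dilution secure this. Release of cyclopropane strain drives the isomerisation, which consumes no reagent.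

Step 7
Reactants: 12 (1S,5S,6R)-6-[4-(allyloxy)-3-methoxyphenyl]-3,7-dioxabicyclo[3.3.0]octan-2-one
Product: 13 (1S,5S,6R)-6-[4-(allyloxy)-3-methoxyphenyl]-3,7-dioxabicyclo[3.3.0]octan-2-ol (anomeric mixture)
Conditions: iBu2AlH (1.2 equiv), CH2Cl2, −78 °C; aq. potassium sodium tartrate
Reagents that add atoms: none
Why: Partial reduction of a γ-lactone to the lactol, the tetrahedral aluminium alkoxide being stable at −78 °C until work-up; the ring-fusion centres are untouched and the anomeric mixture is of no consequence.

Step 8
Reactants: 14 4-bromo-2-methoxyphenol; 15 chlorotriisopropylsilane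
Product: 16 (4-bromo-2-methoxyphenoxy)triisopropylsilane
Conditions: iPr3SiCl, imidazole, DMF, rt
Reagents that add atoms: chlorotriisopropylsilane (15), CC(C)[Si](Cl)(C(C)C)C(C)C
Why: Standard silylation of a phenol; the triisopropylsilyl ether survives Grignard formation, the acid of step 10 and the metathesis, and is cleaved by fluoride at the end.

Step 9
Reactants: 13 (1S,5S,6R)-6-[4-(allyloxy)-3-methoxyphenyl]-3,7-dioxabicyclo[3.3.0]octan-2-ol; 16 (4-bromo-2-methoxyphenoxy)triisopropylsilane
Product: 18 [(3S,4S,5R)-5-[4-(allyloxy)-3-methoxyphenyl]-4-(hydroxymethyl)oxolan-3-yl][3-methoxy-4-(triisopropylsilyloxy)phenyl]methanol (both C7 epimers), via aryl Grignard reagent 17 (not isolated)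
Conditions: Mg, THF, reflux (16 to 17); then 13, THF, 0 °C to rt (3 equiv of 17); aq. NH4Cl
Reagents that add atoms: (4-bromo-2-methoxyphenoxy)triisopropylsilane (16), COc1cc(Br)ccc1O[Si](C(C)C)(C(C)C)C(C)C
Why: Magnesium insertion gives Grignard reagent 17; one equivalent deprotonates the lactol, whose ring-opened hydroxy aldehyde form is then arylated at C7 by 1,2-addition; the C7 carbinol forms as a mixture of epimers, which is acceptable because C7 becomes trigonal again in step 10.

Step 10
Reactants: 18 [(3S,4S,5R)-5-[4-(allyloxy)-3-methoxyphenyl]-4-(hydroxymethyl)oxolan-3-yl][3-methoxy-4-(triisopropylsilyloxy)phenyl]methanol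
Product: 19 (1S,2R,5S,6R)-6-[4-(allyloxy)-3-methoxyphenyl]-2-[3-methoxy-4-(triisopropylsilyloxy)phenyl]-3,7-dioxabicyclo[3.3.0]octane
Conditions: 10-camphorsulfonic acid (10 mol %), CH2Cl2, −20 to 0 °C
Reagents that add atoms: none
Why: Acid-catalysed dehydrative cycloetherification (SN1): the p-silyloxybenzylic alcohol ionises to a cation common to both epimers and the C9' hydroxyl closes ring 1 in a 5-exo-trig mode; allylic 1,3-strain holds H8 in the cation plane beside the aryl group, so the oxygen attacks the face that puts Ar1 exo on the cis-fused bicycle (C7 becomes R); weak acid, low temperature and a short reaction time keep the closure kinetic.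

Step 11
Reactants: 19 (1S,2R,5S,6R)-6-[4-(allyloxy)-3-methoxyphenyl]-2-[3-methoxy-4-(triisopropylsilyloxy)phenyl]-3,7-dioxabicyclo[3.3.0]octane; 20 2-methylbut-2-ene
Product: 21 (1S,2R,5S,6R)-2-[3-methoxy-4-(triisopropylsilyloxy)phenyl]-6-[3-methoxy-4-(3-methylbut-2-enyloxy)phenyl]-3,7-dioxabicyclo[3.3.0]octane
Conditions: second-generation Grubbs catalyst RuCl2(=CHPh)(PCy3)(SIMes) (5 mol %), 2-methylbut-2-ene (large excess), CH2Cl2, rt
Reagents that add atoms: 2-methylbut-2-ene (20), CC=C(C)C
Why: Olefin cross-metathesis of the terminal allyl ether with an excess of the trisubstituted alkene transfers the isopropylidene unit and releases propene, converting the allyl ether directly into the prenyl ether; ethers, the silyl ether and all stereocentres are inert to the ruthenium carbene.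

Step 12
Reactants: 21 (1S,2R,5S,6R)-2-[3-methoxy-4-(triisopropylsilyloxy)phenyl]-6-[3-methoxy-4-(3-methylbut-2-enyloxy)phenyl]-3,7-dioxabicyclo[3.3.0]octane
Product: 22 4-[(1S,2R,5S,6R)-6-[3-methoxy-4-(3-methylbut-2-enyloxy)phenyl]-3,7-dioxabicyclo[3.3.0]octan-2-yl]-2-methoxyphenol (the target)
Conditions: Bu4NF (1.1 equiv), THF, 0 °C; aq. NH4Cl
Reagents that add atoms: none
Why: Fluoride-induced cleavage of the aryl silyl ether, driven by Si–F bond formation; the non-acidic conditions leave the prenyl ether and both benzylic ethers intact, so no stereocentre is at risk.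

## Compound list

1 | coniferaldehyde | COc1cc(/C=C/C=O)ccc1O | starting material
2 | allyl bromide | C=CCBr | starting material
3 | (E)-3-[4-(allyloxy)-3-methoxyphenyl]prop-2-enal | COc1cc(/C=C/C=O)ccc1OCC=C | intermediate
4 | diethyl bromomalonate | CCOC(=O)C(Br)C(=O)OCC | starting material
5 | diethyl (2S,3R)-3-[4-(allyloxy)-3-methoxyphenyl]-2-formylcyclopropane-1,1-dicarboxylate | O=C[C@H]1[C@H](c2ccc(OCC=C)c(OC)c2)C1(C(=O)OCC)C(=O)OCC | intermediate
6 | diethyl (2S,3R)-3-[4-(allyloxy)-3-methoxyphenyl]-2-(hydroxymethyl)cyclopropane-1,1-dicarboxylate | OC[C@H]1[C@H](c2ccc(OCC=C)c(OC)c2)C1(C(=O)OCC)C(=O)OCC | intermediate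
7 | ethyl (1R,5S,6R)-6-[4-(allyloxy)-3-methoxyphenyl]-2-oxo-3-oxabicyclo[3.1.0]hexane-1-carboxylate | O=C1OC[C@H]2[C@H](c3ccc(OCC=C)c(OC)c3)[C@@]12C(=O)OCC | intermediate
8 | dilithium (2S,3R)-3-[4-(allyloxy)-3-methoxyphenyl]-2-(hydroxymethyl)cyclopropane-1,1-dicarboxylate | OC[C@H]1[C@H](c2ccc(OCC=C)c(OC)c2)C1(C(=O)[O-])C(=O)[O-].[Li+].[Li+] | intermediate
9 | (1R,5S,6R)-6-[4-(allyloxy)-3-methoxyphenyl]-2-oxo-3-oxabicyclo[3.1.0]hexane-1-carboxylic acid | O=C1OC[C@H]2[C@H](c3ccc(OCC=C)c(OC)c3)[C@@]12C(=O)O | intermediate
10 | isobutyl carbonic mixed anhydride of acid 9 (same spatial arrangement as 9) | O=C1OC[C@H]2[C@H](c3ccc(OCC=C)c(OC)c3)[C@@]12C(=O)OC(=O)OCC(C)C | intermediate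
11 | (1R,5S,6R)-6-[4-(allyloxy)-3-methoxyphenyl]-1-(hydroxymethyl)-3-oxabicyclo[3.1.0]hexan-2-one (6-exo-aryl) | O=C1OC[C@H]2[C@H](c3ccc(OCC=C)c(OC)c3)[C@@]12CO | intermediate
12 | (1S,5S,6R)-6-[4-(allyloxy)-3-methoxyphenyl]-3,7-dioxabicyclo[3.3.0]octan-2-one (cis-fused, 6-exo-aryl) | O=C1OC[C@@H]2[C@H]1CO[C@H]2c1ccc(OCC=C)c(OC)c1 | intermediate
13 | (1S,5S,6R)-6-[4-(allyloxy)-3-methoxyphenyl]-3,7-dioxabicyclo[3.3.0]octan-2-ol (anomeric mixture) | OC1OC[C@@H]2[C@H]1CO[C@H]2c1ccc(OCC=C)c(OC)c1 | intermediate
14 | 4-bromo-2-methoxyphenol | COc1cc(Br)ccc1O | starting material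
15 | chlorotriisopropylsilane | CC(C)[Si](Cl)(C(C)C)C(C)C | starting material
16 | (4-bromo-2-methoxyphenoxy)triisopropylsilane | COc1cc(Br)ccc1O[Si](C(C)C)(C(C)C)C(C)C | intermediate
17 | [3-methoxy-4-(triisopropylsilyloxy)phenyl]magnesium bromide | COc1cc([Mg]Br)ccc1O[Si](C(C)C)(C(C)C)C(C)C | intermediate
18 | [(3S,4S,5R)-5-[4-(allyloxy)-3-methoxyphenyl]-4-(hydroxymethyl)oxolan-3-yl][3-methoxy-4-(triisopropylsilyloxy)phenyl]methanol (both C7 epimers) | OC[C@@H]1[C@H](C(O)c2ccc(O[Si](C(C)C)(C(C)C)C(C)C)c(OC)c2)CO[C@H]1c1ccc(OCC=C)c(OC)c1 | intermediate
19 | (1S,2R,5S,6R)-6-[4-(allyloxy)-3-methoxyphenyl]-2-[3-methoxy-4-(triisopropylsilyloxy)phenyl]-3,7-dioxabicyclo[3.3.0]octane | COc1cc([C@@H]2OC[C@@H]3[C@H]2CO[C@H]3c2ccc(OCC=C)c(OC)c2)ccc1O[Si](C(C)C)(C(C)C)C(C)C | intermediate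
20 | 2-methylbut-2-ene | CC=C(C)C | starting material
21 | (1S,2R,5S,6R)-2-[3-methoxy-4-(triisopropylsilyloxy)phenyl]-6-[3-methoxy-4-(3-methylbut-2-enyloxy)phenyl]-3,7-dioxabicyclo[3.3.0]octane | COc1cc([C@@H]2OC[C@@H]3[C@H]2CO[C@H]3c2ccc(OCC=C(C)C)c(OC)c2)ccc1O[Si](C(C)C)(C(C)C)C(C)C | intermediate
22 | 4-[(1S,2R,5S,6R)-6-[3-methoxy-4-(3-methylbut-2-enyloxy)phenyl]-3,7-dioxabicyclo[3.3.0]octan-2-yl]-2-methoxyphenol, (7R,7'R,8S,8'S) | COc1cc([C@@H]2OC[C@@H]3[C@H]2CO[C@H]3c2ccc(OCC=C(C)C)c(OC)c2)ccc1O | target

## Step count and least certain steps

Total: 12 steps. Longest linear sequence: 11 steps (steps 1–7 and 9–12); step 8 is a one-step side branch.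

**Step 6 (key step).** The cyclopropane carries only one acceptor, so ionisation may be too slow at temperatures where the product is configurationally stable. Two further processes threaten it: loss of the Lewis-acid-activated C9 hydroxyl with homoallyl-type opening, and re-ionisation of the new C7'–O bond, which would let the exo/endo ratio drift towards equilibrium. The fallback sets out from 11 and gives the cyclopropane a second acceptor. Oxidation of the C9 alcohol with Dess–Martin periodinane should give (1R,5S,6R)-6-[4-(allyloxy)-3-methoxyphenyl]-2-oxo-3-oxabicyclo[3.1.0]hexane-1-carbaldehyde F1. A Cloke–Wilson rearrangement of this formyl cyclopropane (Lewis acid or gentle heating) would then let the formyl oxygen capture C7' to give the dihydrofuran (5S,6R)-6-[4-(allyloxy)-3-methoxyphenyl]-3,7-dioxabicyclo[3.3.0]oct-1(8)-en-2-one F2. Conjugate reduction of its enol-ether double bond with magnesium in methanol, with protonation of C8 from the convex face, returns to the route at 12.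

**Step 2.** With so electron-rich an aryl group the product may open under amine catalysis (elimination through the enamine to an arylidene malonate), and reversible conjugate addition may erode the enantiomeric purity. The fallback sets out from 3 and builds the same bicycle by carbene transfer. 1,2-Reduction (NaBH4, CeCl3) gives (E)-3-[4-(allyloxy)-3-methoxyphenyl]prop-2-en-1-ol F3. Acylation with ethyl malonyl chloride gives the mixed malonate F4, and diazo transfer with a sulfonyl azide gives the diazomalonate F5. Intramolecular cyclopropanation with CuOTf and a chiral bis(oxazoline) ligand then returns to the route at 7: the E-alkene fixes the exo aryl group, and the catalyst fixes the absolute sense, though probably less cleanly than the organocatalyst.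

**Step 10.** The acid that ionises the C7 carbinol can also ionise the existing C7'–O bond, and prolonged exposure would equilibrate either benzylic centre towards the endo isomers; facial selectivity of the closure may also be incomplete. The fallback sets out from 13 and forms the C7–aryl bond on a preformed ring instead of closing a C–O bond at a cation. Acetylation (Ac2O, pyridine) gives the lactol acetate F6. Transmetalation of 17 with ZnBr2 gives the arylzinc bromide F7. BF3·OEt2 at −78 °C then generates the bicyclic oxocarbenium ion, which F7 should attack from the convex face to give the exo-aryl product, returning to the route at 19.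

**Step 11.** Ruthenium hydride species may move the allyl double bond into conjugation with oxygen (propenyl ether formation and loss of the group), and conversion to the trisubstituted alkene may stall. The fallback sets out from 19 and replaces metathesis by dealkylation and alkylation. Pd(PPh3)4 (zerovalent palladium) with morpholine in THF removes the allyl group to give the phenol 4-[(1S,2R,5S,6R)-2-[3-methoxy-4-(triisopropylsilyloxy)phenyl]-3,7-dioxabicyclo[3.3.0]octan-6-yl]-2-methoxyphenol F8. Prenyl bromide with K2CO3 in acetone then returns to the route at 21.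

## Further compounds

F1 | step 6 | (1R,5S,6R)-6-[4-(allyloxy)-3-methoxyphenyl]-2-oxo-3-oxabicyclo[3.1.0]hexane-1-carbaldehyde | O=C1OC[C@H]2[C@H](c3ccc(OCC=C)c(OC)c3)[C@@]12C=O
F2 | step 6 | (5S,6R)-6-[4-(allyloxy)-3-methoxyphenyl]-3,7-dioxabicyclo[3.3.0]oct-1(8)-en-2-one | O=C1OC[C@@H]2C1=CO[C@H]2c1ccc(OCC=C)c(OC)c1
F3 | step 2 | (E)-3-[4-(allyloxy)-3-methoxyphenyl]prop-2-en-1-ol | COc1cc(/C=C/CO)ccc1OCC=C
F4 | step 2 | (E)-3-[4-(allyloxy)-3-methoxyphenyl]prop-2-enyl ethyl malonate | CCOC(=O)CC(=O)OC/C=C/c1ccc(OCC=C)c(OC)c1
F5 | step 2 | (E)-3-[4-(allyloxy)-3-methoxyphenyl]prop-2-enyl ethyl 2-diazomalonate | CCOC(=O)C(=[N+]=[N-])C(=O)OC/C=C/c1ccc(OCC=C)c(OC)c1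
F6 | step 10 | (1S,5S,6R)-6-[4-(allyloxy)-3-methoxyphenyl]-3,7-dioxabicyclo[3.3.0]octan-2-yl acetate (anomeric mixture) | CC(=O)OC1OC[C@@H]2[C@H]1CO[C@H]2c1ccc(OCC=C)c(OC)c1
F7 | step 10 | [3-methoxy-4-(triisopropylsilyloxy)phenyl]zinc bromide | COc1cc([Zn]Br)ccc1O[Si](C(C)C)(C(C)C)C(C)C
F8 | step 11 | 4-[(1S,2R,5S,6R)-2-[3-methoxy-4-(triisopropylsilyloxy)phenyl]-3,7-dioxabicyclo[3.3.0]octan-6-yl]-2-methoxyphenol | COc1cc([C@@H]2OC[C@@H]3[C@H]2CO[C@H]3c2ccc(O)c(OC)c2)ccc1O[Si](C(C)C)(C(C)C)C(C)C
A1 | alternative 1 | trans,trans-3-[hydroxy(3-methoxy-4-prenyloxyphenyl)methyl]-4-[2-(3-methoxy-4-triisopropylsilyloxyphenyl)-1,3-dithian-2-yl]-5-menthyloxy-γ-butyrolactone | O=C1[C@@H]([C@@H](O)c2ccc(OCC=C(C)C)c(OC)c2)[C@H](C2(c3ccc(O[Si](C(C)C)(C(C)C)C(C)C)c(OC)c3)SCCCS2)[C@@H](O[C@H]2C[C@@H](C)CC[C@@H]2C(C)C)O1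
A2 | alternative 1 | (5S)-5-[(1S,2R,5S)-menthyloxy]furan-2(5H)-one | O=C1C=C[C@@H](O[C@H]2C[C@@H](C)CC[C@@H]2C(C)C)O1
A3 | alternative 1 | 2-[3-methoxy-4-(triisopropylsilyloxy)phenyl]-1,3-dithiane | COc1cc(C2SCCCS2)ccc1O[Si](C(C)C)(C(C)C)C(C)C
A4 | alternative 1 | 3-methoxy-4-(3-methylbut-2-enyloxy)benzaldehyde | COc1cc(C=O)ccc1OCC=C(C)C
A5 | alternative 2 | bis-silyl ether of (7R,7'R,8S,8'S)-pinoresinol (tert-butyldimethylsilyl on Ar2, triisopropylsilyl on Ar1) | COc1cc([C@@H]2OC[C@@H]3[C@H]2CO[C@H]3c2ccc(O[Si](C)(C)C(C)(C)C)c(OC)c2)ccc1O[Si](C(C)C)(C(C)C)C(C)C
A6 | alternative 2 | cinnamyl ether of the aryl(oxiranyl)methanol, C7 arranged as in the target, epoxide carbon either way | COc1cc([C@H](OC/C=C/c2ccc(O[Si](C)(C)C(C)(C)C)c(OC)c2)C2CO2)ccc1O[Si](C(C)C)(C(C)C)C(C)C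
A7 | alternative 3 | C2-symmetric 1,4-diaryl-2,3-bis(hydroxymethyl)butane-1,4-diol with the (8S,8'S) pair | COc1cc([C@@H](O)[C@H](CO)[C@@H](CO)[C@H](O)c2ccc(O[Si](C(C)C)(C(C)C)C(C)C)c(OC)c2)ccc1O[Si](C(C)C)(C(C)C)C(C)C
A8 | alternative 3 | C2-symmetric 1,4-diaryl-2,3-dimethylenebutane-1,4-diol | COc1cc([C@@H](O)C(=C)C(=C)[C@H](O)c2ccc(O[Si](C(C)C)(C(C)C)C(C)C)c(OC)c2)ccc1O[Si](C(C)C)(C(C)C)C(C)C
A9 | alternative 3 | (7R,7'R,8S,8'S)-pinoresinol | COc1cc([C@@H]2OC[C@@H]3[C@H]2CO[C@H]3c2ccc(O)c(OC)c2)ccc1O
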